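## The problem

The target is an achiral tridepside in which three 6-methylbenzoate rings (A, B, C) are joined by two aryl ester bonds: the C1 carbonyl of ring A esterifies the C4 oxygen of ring B, and the C1 carbonyl of ring B esterifies the C4 oxygen of ring C, which ends in a free salicylic-type acid. There is no stereocentre, so the task is one of regiocontrol and functional-group tolerance. Rings B and C are both orsellinate units, whereas ring A is pentasubstituted (C1 carbonyl, C2 OMe, C3 and C4 OH, C5 H, C6 CH3), so one of three contiguous oxygens has to be methylated selectively. Both depside bonds are aryl esters that hydroxide, alkoxide or amines cleave or scramble, the ring A catechol is oxidised readily in base, and the 2-hydroxy-6-methylbenzoic acid of ring C loses CO2 in hot acid; the end game therefore has to be neutral. The ring A carbonyl is flanked by OMe and CH3, so its acid should be obtained free without saponifying a doubly ortho-substituted ester and must then be forced onto a phenol. The feature that opens the key step is that CH3 (C6) and CO2H (C1) of ring A sit on adjacent carbons, with the C2 methoxy oxygen directly beside C1. A C1–C6 aryne polarised by that oxygen can accept a methyl nucleophile at C6 and CO2 at C1.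

## Retrosynthesis

**22 from 21.** The last cut removes three O–benzyl bonds (two ethers on ring A, one ester on ring C). Hydrogenolysis is neutral, leaves aryl esters alone and needs a single reagent. Silyl or acetal groups would need fluoride or acid in the presence of a free catechol. Precursor 21 already holds every skeletal bond.

**21 from 14 and 20.** The ring A acyl–oxygen bond to C4 of ring B is cut. Cutting the B–C ester last would carry the aryne-derived ring through more steps. Cutting here keeps that acid (14) for the penultimate step and leaves a B–C diphenol ester (20) built from one commercial acid. Of the three hydroxyls in 20, only the ring B C4 hydroxyl is not hydrogen-bonded to an ester carbonyl. The forward reaction must activate a doubly ortho-substituted acid without generating phenoxides that would scramble the existing depside bond.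

**14 from 8, 9 and 10 (key disconnection).** C6–CH3 and C1–CO2H are cut together. Cutting only C1–CO2H would require metalation of a tetra-substituted toluene between OMe and CH3. Cutting only C6–CH3 would require ortho-methylation of a benzoate. The double cut leads to triflate 8, a benzene carrying only heteroatoms, each placed by phenol chemistry. The forward reaction must give aryne 12 from 8 via the magnesiated triflate 11, add methylmagnesium bromide 9 at C6 only, and trap arylmagnesium 13 with CO2 (10).

**8 from 7, and 7 from 6.** The S–O bond (triflation) and the C6–I bond are cut. In phenol 6 the para position and one ortho position carry oxygen, so C6 is the only site a phenoxide can direct iodine to.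

**6 from 4.** The C1–O bond is traced back to a C1–CHO bond via formate 5 (Baeyer–Villiger/Dakin-type oxidation). The aldehyde serves as a masked phenol and also as the chelating group that distinguishes the C2 oxygen in the next cut.

**4 from 3, and 3 from 1 and 2.** The O–CH3 bond at C2 and the O–benzyl bonds at C3 and C4 are cut. In 2,3,4-trihydroxybenzaldehyde 1 the C2 hydroxyl is chelated to the aldehyde, so two equivalents of benzyl bromide 2 should take the other two oxygens first and the methyl group then goes to C2. The whole oxygen pattern of ring A is bought intact.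

**20 from 19, and 19 from 18 and 16.** Two O–Si bonds and then the B–C ester bond are cut. Ring B must arrive as an acid with its own phenols masked by a group orthogonal to benzyl, so silyl ethers are used (18). Ring C arrives as benzyl orsellinate 16, whose C4 hydroxyl is the only reactive one.

**16 and 18 from 15.** Both orsellinate partners come from orsellinic acid 15: carboxylate benzylation with 2 gives 16, and exhaustive silylation to 17 followed by selective silyl ester hydrolysis gives 18.

## Roads not taken

Alternative 1: Ring A is cut at C1–C6 and C3–C4 and assembled from acyclic esters. In the forward key step the sodium enolate of methyl 4-(benzyloxy)-3-oxobutanoate A1 adds to methyl crotonate A2, and the benzyloxy-bearing carbon then acylates on the crotonate ester to give the cyclohexanedione A3. Dehydrogenation would give methyl 3-(benzyloxy)-2,4-dihydroxy-6-methylbenzoate A4.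
- Merits: cheap reagents, no cryogenic organometallics, easy scale-up, and a C3 oxygen that is already differentiated.
- Weak points: A3 must be aromatised by an oxidant that spares the benzyl ether. The C2 and C4 hydroxyls of A4 still have to be told apart (benzylate C4, then methylate the chelated C2). The acid emerges as a methyl ester between two ortho substituents, so reaching 14 needs hot hydroxide.
- Comparison: the step count to 14 is about the same as steps 1–6, and this road is operationally simpler and cheaper. The chosen plan offers in return a ring that is aromatic and correctly oxygenated from the first step, a C2 oxygen singled out by chelation, and a carboxyl that is formed free.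

Alternative 2: Ring A is cut at C1–C2 and C5–C6 and built last, on the finished depside. In the forward key step the silyl ketene acetal diene A5 (2-benzyloxy, 3-silyloxy, 1-methoxy-1-silyloxy) undergoes a Diels–Alder reaction with the but-2-ynoate ester A6, a fully benzylated ring B–ring C depside acylated at the ring B C4 oxygen. Loss of methanol during aromatisation gives tridepside A7 directly.
- Merits: it is the most convergent option. The A–B ester is made as an unhindered butynoate before ring A exists, so the hindered esterification of step 11 is avoided. That is a real advantage.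
- Weak points: a but-2-ynoate is a sluggish dienophile and needs heat, which the hydrolytically fragile tetra-oxygenated diene A5 and two aryl esters must survive. A7 still needs methylation of a chelated C2 hydroxyl beside a base-labile aryl silyl ether, then desilylation. The least predictable step consumes the most advanced material.
- Comparison: the chosen plan takes its risk on a small ring made from a cheap aldehyde and has the methoxy group in place from step 2.

Alternative 3: The cut is made in ring B (ester C–O and C1–C6), not ring A. In the forward key step the diketo-dioxinone A8 is thermolysed in the presence of the ring C phenol A9. The ester C–O bond forms by ketene capture, and the tethered triketo chain then folds by C2-to-C7 aldol condensation and dehydration to depside A10, with both ring B hydroxyls free.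
- Merits: the B–C ester forms without activating a hindered acid. Ring B emerges with free hydroxyls, so no silyl on/off pair is needed; in protecting-group economy it is at least as good as steps 8–10.
- Weak points: it leaves ring A, which holds all the real difficulty, untouched. A8 takes several steps to make. A9 needs its chelated hydroxyl benzylated while the C4 hydroxyl stays free. Ring B is built de novo although orsellinic acid 15 is commercial.
- Comparison: it is a possible replacement for the B–C branch, not a competitor to the ring A plan. The chosen plan has four routine steps from one commercial acid.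

Key step: step 6

## Route

Remark: the target has no stereocentre, so no SMILES carries stereodescriptors. The halide on magnesium in 11 and 13 is written as a single halide although chloride and bromide are both present.

Step 1
Reactants: 1 2,3,4-trihydroxybenzaldehyde; 2 benzyl bromide
Product: 3 3,4-bis(benzyloxy)-2-hydroxybenzaldehyde
Conditions: BnBr (2.1 equiv), K2CO3, acetone, reflux, N2
Reagents that add atoms: benzyl bromide, BrCc1ccccc1
Why: Twofold Williamson etherification in which two equivalents of 2 are taken up, one for each benzyl ether of 3; the C2 hydroxyl is hydrogen-bonded to the aldehyde and its phenoxide is delocalised into the carbonyl, so the halide should take the C4 and C3 oxygens and leave the chelated one, as in partial alkylation of 2,3,4-trihydroxyaryl carbonyl compounds.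

Step 2
Reactants: 3 3,4-bis(benzyloxy)-2-hydroxybenzaldehyde
Product: 4 3,4-bis(benzyloxy)-2-methoxybenzaldehyde
Conditions: MeI, K2CO3, DMF, 50 °C
Reagents that add atoms: iodomethane, CI
Why: Williamson methylation of the remaining chelated phenol, which should yield to MeI in a dipolar aprotic solvent on warming; this fixes the C2 methoxy group of ring A.

Step 3
Reactants: 4 3,4-bis(benzyloxy)-2-methoxybenzaldehyde
Product: 6 3,4-bis(benzyloxy)-2-methoxyphenol, via aryl formate 5 (not isolated)
Conditions: mCPBA, CH2Cl2, 0 °C to rt; aq. NaHCO3 wash; then K2CO3 (cat.), MeOH, rt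
Reagents that add atoms: 3-chloroperoxybenzoic acid (mCPBA), O=C(OO)c1cccc(Cl)c1
Why: Baeyer–Villiger (Dakin-type) oxidation; the aryl group carries ortho and para oxygen donors and should migrate in preference to hydride to give formate 5, which mild methanolysis cleaves to the phenol.

Step 4
Reactants: 6 3,4-bis(benzyloxy)-2-methoxyphenol
Product: 7 3,4-bis(benzyloxy)-6-iodo-2-methoxyphenol
Conditions: I2 (1.0 equiv), morpholine, CH2Cl2, 0 °C to rt
Reagents that add atoms: iodine, II
Why: Electrophilic aromatic iodination of the phenol by the morpholine–iodine complex under phenoxide-like activation; the para position (C4) and one ortho position (C2) carry oxygen, so C6 is the only site activated by the phenoxide, while C5 is meta to it.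

Step 5
Reactants: 7 3,4-bis(benzyloxy)-6-iodo-2-methoxyphenol
Product: 8 3,4-bis(benzyloxy)-6-iodo-2-methoxyphenyl trifluoromethanesulfonate
Conditions: Tf2O, pyridine, CH2Cl2, 0 °C
Reagents that add atoms: trifluoromethanesulfonic anhydride, O=S(=O)(OS(=O)(=O)C(F)(F)F)C(F)(F)F
Why: O-sulfonylation of the phenol; this places the leaving group at C1 beside the iodide at C6, the 1,2-relationship needed for aryne formation.

Step 6
Reactants: 8 3,4-bis(benzyloxy)-6-iodo-2-methoxyphenyl trifluoromethanesulfonate; 9 methylmagnesium bromide; 10 carbon dioxide
Product: 14 3,4-bis(benzyloxy)-2-methoxy-6-methylbenzoic acid, via ortho-magnesiated aryl triflate 11 (not isolated), via aryne 12 (not isolated), via arylmagnesium bromide 13 (not isolated)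
Conditions: MeMgBr (4 equiv), THF, −78 °C; iPrMgCl·LiCl (1.05 equiv), slow addition, −78 to 0 °C; then CO2 (gas), −20 °C to rt; aq. HCl
Reagents that add atoms: none
Why: Iodine–magnesium exchange at C6 by iPrMgCl·LiCl should be fast at −78 °C because the ortho triflate activates that carbon, and 11 then loses MgCl(OTf) to give aryne 12 across C1–C6. Methylmagnesium bromide is present in excess while the isopropyl reagent is consumed as it is added, so it should be the nucleophile that adds to the strained triple bond (carbomagnesiation) to give 13, which CO2 carboxylates at C1. The closest known reaction type is the addition of Grignard reagents to arynes released from 2-halogenoaryl sulfonates with electrophilic capture of the new arylmagnesium, including three-component aryne couplings that end with CO2. No ring is closed and no stereocentre is formed; two skeletal C–C bonds (C6–CH3 and C1–CO2H) are made. The selectivity required is regiochemical: methyl must go to C6 and magnesium to C1. The C2 methoxy oxygen should secure this, because its inductive pull distorts the aryne so that C6 is the more linear, more electrophilic terminus and the carbanion developing at C1 is stabilised and chelated by the neighbouring oxygen; the benzyloxy groups at C3 and C4 are remote and their weak inductive effects oppose each other. Acidic work-up should deliver the free acid directly, so no doubly ortho-substituted ester has to be saponified.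

Step 7
Reactants: 15 orsellinic acid (2,4-dihydroxy-6-methylbenzoic acid); 2 benzyl bromide
Product: 16 benzyl 2,4-dihydroxy-6-methylbenzoate (benzyl orsellinate)
Conditions: BnBr (1.05 equiv), KHCO3, DMF, rt
Reagents that add atoms: none
Why: Chemoselective SN2 alkylation of the carboxylate; hydrogencarbonate deprotonates only the carboxylic acid, so both phenols should stay free.

Step 8
Reactants: 15 orsellinic acid
Product: 18 2,4-bis[(tert-butyldimethylsilyl)oxy]-6-methylbenzoic acid, via silyl ester 17 (not isolated)
Conditions: TBSCl (3.5 equiv), imidazole, DMF, rt; then AcOH, THF, H2O, rt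
Reagents that add atoms: tert-butyldimethylsilyl chloride, CC(C)(C)[Si](C)(C)Cl
Why: Exhaustive silylation of the carboxyl and both phenols gives 17; silyl esters hydrolyse far faster than aryl silyl ethers, so mild aqueous acid should free only the carboxylic acid and leave both silyl ethers of 18 in place.

Step 9
Reactants: 18 2,4-bis[(tert-butyldimethylsilyl)oxy]-6-methylbenzoic acid; 16 benzyl 2,4-dihydroxy-6-methylbenzoate
Product: 19 benzyl 4-({2,4-bis[(tert-butyldimethylsilyl)oxy]-6-methylbenzoyl}oxy)-2-hydroxy-6-methylbenzoate
Conditions: DCC, DMAP (cat.), CH2Cl2, 0 °C to rt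
Reagents that add atoms: none
Why: Steglich esterification; of the two phenols in 16 the C4 hydroxyl should react, because the C2 hydroxyl is hydrogen-bonded to the ester carbonyl and hindered, and the silyl ethers prevent ring B from acylating itself.

Step 10
Reactants: 19 benzyl 4-({2,4-bis[(tert-butyldimethylsilyl)oxy]-6-methylbenzoyl}oxy)-2-hydroxy-6-methylbenzoate
Product: 20 benzyl 4-[(2,4-dihydroxy-6-methylbenzoyl)oxy]-2-hydroxy-6-methylbenzoate
Conditions: HF·pyridine, THF, 0 °C to rt
Reagents that add atoms: none
Why: Fluoride-driven cleavage of the two aryl silyl ethers under weakly acidic, non-nucleophilic conditions, which should leave the aryl ester and the benzyl ester intact.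

Step 11
Reactants: 14 3,4-bis(benzyloxy)-2-methoxy-6-methylbenzoic acid; 20 benzyl 4-[(2,4-dihydroxy-6-methylbenzoyl)oxy]-2-hydroxy-6-methylbenzoate
Product: 21 benzyl 4-[(4-{[3,4-bis(benzyloxy)-2-methoxy-6-methylbenzoyl]oxy}-2-hydroxy-6-methylbenzoyl)oxy]-2-hydroxy-6-methylbenzoate
Conditions: TFAA, toluene, rt
Reagents that add atoms: none
Why: Esterification through the mixed trifluoroacetic anhydride; the electron-rich, doubly ortho-substituted acid should ionise readily to an acylium-like species that is captured by the only non-chelated phenol of 20 (ring B, C4), and the acidic medium generates no phenoxide that could transesterify the existing depside bond.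

Step 12
Reactants: 21 benzyl 4-[(4-{[3,4-bis(benzyloxy)-2-methoxy-6-methylbenzoyl]oxy}-2-hydroxy-6-methylbenzoyl)oxy]-2-hydroxy-6-methylbenzoate
Product: 22 4-[(4-{[3,4-dihydroxy-2-methoxy-6-methylbenzoyl]oxy}-2-hydroxy-6-methylbenzoyl)oxy]-2-hydroxy-6-methylbenzoic acid (target, CNP0277338.0)
Conditions: H2 (1 atm), 10% Pd/C, EtOAc, rt
Reagents that add atoms: none
Why: Catalytic hydrogenolysis of two benzyl ethers and one benzyl ester under neutral conditions; aryl esters and the arene rings should not be reduced.

## Compound list

1 | 2,3,4-trihydroxybenzaldehyde | O=Cc1ccc(O)c(O)c1O | starting material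
2 | benzyl bromide | BrCc1ccccc1 | starting material
3 | 3,4-bis(benzyloxy)-2-hydroxybenzaldehyde | O=Cc1ccc(OCc2ccccc2)c(OCc2ccccc2)c1O | intermediate
4 | 3,4-bis(benzyloxy)-2-methoxybenzaldehyde | COc1c(C=O)ccc(OCc2ccccc2)c1OCc1ccccc1 | intermediate
5 | 3,4-bis(benzyloxy)-2-methoxyphenyl formate | COc1c(OC=O)ccc(OCc2ccccc2)c1OCc1ccccc1 | intermediate
6 | 3,4-bis(benzyloxy)-2-methoxyphenol | COc1c(O)ccc(OCc2ccccc2)c1OCc1ccccc1 | intermediate
7 | 3,4-bis(benzyloxy)-6-iodo-2-methoxyphenol | COc1c(O)c(I)cc(OCc2ccccc2)c1OCc1ccccc1 | intermediate
8 | 3,4-bis(benzyloxy)-6-iodo-2-methoxyphenyl trifluoromethanesulfonate | COc1c(OCc2ccccc2)c(OCc2ccccc2)cc(I)c1OS(=O)(=O)C(F)(F)F | intermediate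
9 | methylmagnesium bromide | C[Mg]Br | starting material
10 | carbon dioxide | O=C=O | starting material
11 | 4,5-bis(benzyloxy)-3-methoxy-2-[(trifluoromethanesulfonyl)oxy]phenylmagnesium chloride | COc1c(OCc2ccccc2)c(OCc2ccccc2)cc([Mg]Cl)c1OS(=O)(=O)C(F)(F)F | intermediate
12 | 4,5-bis(benzyloxy)-3-methoxybenzyne (1,2-didehydrobenzene) | COC1=C(OCc2ccccc2)C(OCc2ccccc2)=CC#C1 | intermediate
13 | 3,4-bis(benzyloxy)-2-methoxy-6-methylphenylmagnesium bromide | COc1c(OCc2ccccc2)c(OCc2ccccc2)cc(C)c1[Mg]Br | intermediate
14 | 3,4-bis(benzyloxy)-2-methoxy-6-methylbenzoic acid | COc1c(OCc2ccccc2)c(OCc2ccccc2)cc(C)c1C(=O)O | intermediate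
15 | orsellinic acid (2,4-dihydroxy-6-methylbenzoic acid) | Cc1cc(O)cc(O)c1C(=O)O | starting material
16 | benzyl 2,4-dihydroxy-6-methylbenzoate | Cc1cc(O)cc(O)c1C(=O)OCc1ccccc1 | intermediate
17 | tert-butyldimethylsilyl 2,4-bis[(tert-butyldimethylsilyl)oxy]-6-methylbenzoate | Cc1cc(O[Si](C)(C)C(C)(C)C)cc(O[Si](C)(C)C(C)(C)C)c1C(=O)O[Si](C)(C)C(C)(C)C | intermediate
18 | 2,4-bis[(tert-butyldimethylsilyl)oxy]-6-methylbenzoic acid | Cc1cc(O[Si](C)(C)C(C)(C)C)cc(O[Si](C)(C)C(C)(C)C)c1C(=O)O | intermediate
19 | benzyl 4-({2,4-bis[(tert-butyldimethylsilyl)oxy]-6-methylbenzoyl}oxy)-2-hydroxy-6-methylbenzoate | Cc1cc(O[Si](C)(C)C(C)(C)C)cc(O[Si](C)(C)C(C)(C)C)c1C(=O)Oc1cc(C)c(C(=O)OCc2ccccc2)c(O)c1 | intermediate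
20 | benzyl 4-[(2,4-dihydroxy-6-methylbenzoyl)oxy]-2-hydroxy-6-methylbenzoate | Cc1cc(O)cc(O)c1C(=O)Oc1cc(C)c(C(=O)OCc2ccccc2)c(O)c1 | intermediate
21 | benzyl 4-[(4-{[3,4-bis(benzyloxy)-2-methoxy-6-methylbenzoyl]oxy}-2-hydroxy-6-methylbenzoyl)oxy]-2-hydroxy-6-methylbenzoate | COc1c(OCc2ccccc2)c(OCc2ccccc2)cc(C)c1C(=O)Oc1cc(C)c(C(=O)Oc2cc(C)c(C(=O)OCc3ccccc3)c(O)c2)c(O)c1 | intermediate
22 | 4-[(4-{[3,4-dihydroxy-2-methoxy-6-methylbenzoyl]oxy}-2-hydroxy-6-methylbenzoyl)oxy]-2-hydroxy-6-methylbenzoic acid | COc1c(O)c(O)cc(C)c1C(=O)Oc1cc(C)c(C(=O)Oc2cc(C)c(C(=O)O)c(O)c2)c(O)c1 | target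

## Step count and risks

Total: 12 steps. Longest linear sequence: 8 steps (steps 1–6, 11 and 12, from 2,3,4-trihydroxybenzaldehyde 1). The B–C branch (steps 7–10) joins at step 11.

**Step 6 (key step).**
- **What may go wrong:** competing addition of the isopropyl Grignard reagent to the aryne if exchange and elimination are not well separated from nucleophile delivery; attack at the sulfur of the triflate returning phenol 7; protonation of the hindered arylmagnesium before carboxylation; or erosion of regioselectivity.
- **Fallback:** this avoids the aryne altogether and sets out from 8. Chemoselective Negishi methylation at the C–I bond (MeZnCl, Pd(PPh3)4, THF) should give 3,4-bis(benzyloxy)-2-methoxy-6-methylphenyl trifluoromethanesulfonate F1. Palladium-catalysed hydroxycarbonylation of the remaining triflate (Pd(OAc)2, dppf, KOAc, CO, DMSO, 70 °C) then returns to the route at 14.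

**Step 1.**
- **What may go wrong:** incomplete discrimination between the chelated C2 hydroxyl and the C3 hydroxyl (over-alkylation or alkylation at C2), and air oxidation of the polyphenoxide.
- **Fallback:** set out from 1 and 2, benzylate exhaustively (excess BnBr, K2CO3, DMF) to 2,3,4-tris(benzyloxy)benzaldehyde F2, then remove only the benzyl ether ortho to the aldehyde by chelation-controlled cleavage with MgBr2·OEt2 in toluene/Et2O at reflux. This returns to the route at 3.

**Step 4.**
- **What may go wrong:** competing iodination at C5 (ortho to the C4 benzyloxy group, para to the methoxy group) if the phenol reacts in its neutral form; second iodination; or oxidation of the electron-rich phenol by iodine.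
- **Fallback:** replace electrophilic substitution by directed ortho-metalation, setting out from 6. Carbamoylation (ClCONEt2, NaH, THF) gives 3,4-bis(benzyloxy)-2-methoxyphenyl N,N-diethylcarbamate F3. Lithiation ortho to the carbamate (sBuLi, TMEDA, THF, −78 °C) and quenching with I2 gives 3,4-bis(benzyloxy)-6-iodo-2-methoxyphenyl N,N-diethylcarbamate F4. Hydrolysis (NaOH, EtOH, H2O, reflux) returns to the route at 7.

**Step 9.**
- **What may go wrong:** migration of the ortho silyl group from the phenol oxygen to the carboxylate before or during activation, and rearrangement of the hindered O-acylisourea to the N-acylurea, both lowering conversion to the ester.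
- **Fallback:** use benzyl protection throughout, setting out from 15 (with 2 and 16). Exhaustive benzylation (BnBr, K2CO3, DMF) gives benzyl 2,4-bis(benzyloxy)-6-methylbenzoate F5. Saponification (KOH, aq. DMSO, 80 °C) gives 2,4-bis(benzyloxy)-6-methylbenzoic acid F6. Esterification with 16 (TFAA, toluene) gives benzyl 4-{[2,4-bis(benzyloxy)-6-methylbenzoyl]oxy}-2-hydroxy-6-methylbenzoate F7. Hydrogenolysis (H2, Pd/C) gives lecanoric acid F8. Carboxylate-selective benzylation (BnBr, KHCO3, DMF) returns to the route at 20.

**Step 11.**
- **What may go wrong:** slow acyl transfer from the doubly ortho-substituted acid, acylation of a chelated hydroxyl, or acid-promoted transacylation of the existing B–C depside bond.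
- **Fallback:** change the order of ester formation, setting out from 14. Esterify 14 with allyl 2,4-dihydroxy-6-methylbenzoate F9 (from 15, allyl bromide, KHCO3, DMF), through the acid chloride of 14 ((COCl)2, cat. DMF; then pyridine). No other ester is present at this stage. This gives allyl 4-{[3,4-bis(benzyloxy)-2-methoxy-6-methylbenzoyl]oxy}-2-hydroxy-6-methylbenzoate F10. Deallylation (Pd(PPh3)4, PhSiH3, CH2Cl2) gives 4-{[3,4-bis(benzyloxy)-2-methoxy-6-methylbenzoyl]oxy}-2-hydroxy-6-methylbenzoic acid F11. Steglich coupling with 16 (DCC, cat. DMAP) returns to the route at 21.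

## Further compounds

F1 | step 6 | 3,4-bis(benzyloxy)-2-methoxy-6-methylphenyl trifluoromethanesulfonate | COc1c(OCc2ccccc2)c(OCc2ccccc2)cc(C)c1OS(=O)(=O)C(F)(F)F
F2 | step 1 | 2,3,4-tris(benzyloxy)benzaldehyde | O=Cc1ccc(OCc2ccccc2)c(OCc2ccccc2)c1OCc1ccccc1
F3 | step 4 | 3,4-bis(benzyloxy)-2-methoxyphenyl N,N-diethylcarbamate | CCN(CC)C(=O)Oc1ccc(OCc2ccccc2)c(OCc2ccccc2)c1OC
F4 | step 4 | 3,4-bis(benzyloxy)-6-iodo-2-methoxyphenyl N,N-diethylcarbamate | CCN(CC)C(=O)Oc1c(I)cc(OCc2ccccc2)c(OCc2ccccc2)c1OC
F5 | step 9 | benzyl 2,4-bis(benzyloxy)-6-methylbenzoate | Cc1cc(OCc2ccccc2)cc(OCc2ccccc2)c1C(=O)OCc1ccccc1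
F6 | step 9 | 2,4-bis(benzyloxy)-6-methylbenzoic acid | Cc1cc(OCc2ccccc2)cc(OCc2ccccc2)c1C(=O)O
F7 | step 9 | benzyl 4-{[2,4-bis(benzyloxy)-6-methylbenzoyl]oxy}-2-hydroxy-6-methylbenzoate | Cc1cc(OCc2ccccc2)cc(OCc2ccccc2)c1C(=O)Oc1cc(C)c(C(=O)OCc2ccccc2)c(O)c1
F8 | step 9 | lecanoric acid, 4-[(2,4-dihydroxy-6-methylbenzoyl)oxy]-2-hydroxy-6-methylbenzoic acid | Cc1cc(O)cc(O)c1C(=O)Oc1cc(C)c(C(=O)O)c(O)c1
F9 | step 11 | allyl 2,4-dihydroxy-6-methylbenzoate | C=CCOC(=O)c1c(C)cc(O)cc1O
F10 | step 11 | allyl 4-{[3,4-bis(benzyloxy)-2-methoxy-6-methylbenzoyl]oxy}-2-hydroxy-6-methylbenzoate | COc1c(OCc2ccccc2)c(OCc2ccccc2)cc(C)c1C(=O)Oc1cc(C)c(C(=O)OCC=C)c(O)c1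
F11 | step 11 | 4-{[3,4-bis(benzyloxy)-2-methoxy-6-methylbenzoyl]oxy}-2-hydroxy-6-methylbenzoic acid | COc1c(OCc2ccccc2)c(OCc2ccccc2)cc(C)c1C(=O)Oc1cc(C)c(C(=O)O)c(O)c1
A1 | alternative 1 | methyl 4-(benzyloxy)-3-oxobutanoate | COC(=O)CC(=O)COCc1ccccc1
A2 | alternative 1 | methyl (E)-but-2-enoate (methyl crotonate) | C/C=C/C(=O)OC
A3 | alternative 1 | methyl 3-(benzyloxy)-6-methyl-2,4-dioxocyclohexane-1-carboxylate, racemic, dienol tautomer, one enantiomer drawn | COC(=O)C1=C(O)C(OCc2ccccc2)=C(O)C[C@@H]1C
A4 | alternative 1 | methyl 3-(benzyloxy)-2,4-dihydroxy-6-methylbenzoate | COC(=O)c1c(C)cc(O)c(OCc2ccccc2)c1O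
A5 | alternative 2 | 2-(benzyloxy)-3-[(tert-butyldimethylsilyl)oxy]-1-methoxy-1-[(trimethylsilyl)oxy]buta-1,3-diene, ketene acetal geometry not defined | C=C(O[Si](C)(C)C(C)(C)C)C(OCc1ccccc1)=C(OC)O[Si](C)(C)C
A6 | alternative 2 | benzyl 2-(benzyloxy)-4-{[2-(benzyloxy)-4-(but-2-ynoyloxy)-6-methylbenzoyl]oxy}-6-methylbenzoate | CC#CC(=O)Oc1cc(C)c(C(=O)Oc2cc(C)c(C(=O)OCc3ccccc3)c(OCc3ccccc3)c2)c(OCc2ccccc2)c1
A7 | alternative 2 | benzyl 2-(benzyloxy)-4-{[2-(benzyloxy)-4-({3-(benzyloxy)-4-[(tert-butyldimethylsilyl)oxy]-2-hydroxy-6-methylbenzoyl}oxy)-6-methylbenzoyl]oxy}-6-methylbenzoate | Cc1cc(O[Si](C)(C)C(C)(C)C)c(OCc2ccccc2)c(O)c1C(=O)Oc1cc(C)c(C(=O)Oc2cc(C)c(C(=O)OCc3ccccc3)c(OCc3ccccc3)c2)c(OCc2ccccc2)c1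
A8 | alternative 3 | 6-(2,4-dioxopentyl)-2,2-dimethyl-4H-1,3-dioxin-4-one | CC(=O)CC(=O)CC1=CC(=O)OC(C)(C)O1
A9 | alternative 3 | benzyl 2-(benzyloxy)-4-hydroxy-6-methylbenzoate | Cc1cc(O)cc(OCc2ccccc2)c1C(=O)OCc1ccccc1
A10 | alternative 3 | benzyl 2-(benzyloxy)-4-[(2,4-dihydroxy-6-methylbenzoyl)oxy]-6-methylbenzoate | Cc1cc(O)cc(O)c1C(=O)Oc1cc(C)c(C(=O)OCc2ccccc2)c(OCc2ccccc2)c1
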